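**Retrosynthetic overview**
1. Target 16 ⇐ acid (oxabicycle → 1-naphthol, acetonide off) ⇐ 1,4-epoxynaphthalene 14 ⇐ [4+2] of 3-methoxybenzyne with furyl tetralone 12 (naphthalene ring formed last).
2. Tetralone ring of 12 ⇐ aryl triflate/vinyl compound 10 by hydroboration and carbonylative ring closure (CO becomes C1).
3. Benzylic stereocentre ⇐ aromatic Claisen rearrangement of aryl allyl ether 6 (key aryl–C bond, 1,3-chirality transfer); the phenol OH it leaves becomes the triflate.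
4. Ether 6 ⇐ phenol 1 + (R)-but-3-yn-2-ol 2 (Mitsunobu, inversion) + 2-bromofuran 4 (hydroboration/Suzuki).
5. Ring order: benzodioxole and furan bought → cyclohexanone ring → second benzene ring of the naphthalene.

Assumption: 1, 2 (single enantiomer), 4 and 13 are bought as such; the route is a paper design and has not been run.

**Step 1**
Reactants: 1 2,2-dimethyl-1,3-benzodioxol-4-ol; 2 (R)-but-3-yn-2-ol
Product: 3 (S)-4-(but-3-yn-2-yloxy)-2,2-dimethyl-1,3-benzodioxole
Conditions: PPh3, DIAD, THF, 0 °C → rt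
Reagents that add atoms: none
Why: Mitsunobu reaction; the phenoxide displaces the activated propargylic oxygen by SN2, so the bought (R) centre is cleanly inverted to (S).

**Step 2**
Reactants: 3 (S)-4-(but-3-yn-2-yloxy)-2,2-dimethyl-1,3-benzodioxole; 4 2-bromofuran
Product: 6 (S,E)-4-{[4-(furan-2-yl)but-3-en-2-yl]oxy}-2,2-dimethyl-1,3-benzodioxole, via alkenyl pinacol boronate 5 (not isolated)
Conditions: HBpin, Cp2Zr(H)Cl (5 mol %), Et3N (10 mol %), 60 °C; then 4, Pd(dppf)Cl2 (3 mol %), aq. K3PO4, THF, ≤50 °C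
Reagents that add atoms: none
Why: Zr-catalysed syn hydroboration gives only the (E)-alkenyl boronate and Suzuki–Miyaura coupling keeps that geometry; the carbinol centre is not touched (mild temperature limits Pd ionisation of the allylic ether).

**Step 3**
Reactants: 6 (S,E)-4-{[4-(furan-2-yl)but-3-en-2-yl]oxy}-2,2-dimethyl-1,3-benzodioxole
Product: 8 5-[(1R,2E)-1-(furan-2-yl)but-2-en-1-yl]-2,2-dimethyl-1,3-benzodioxol-4-ol, via ortho-dienone 7 (not isolated)
Conditions: PhNEt2, 180 °C, sealed tube, Ar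
Reagents that add atoms: none
Why: Aromatic Claisen ([3,3]-sigmatropic) rearrangement to the only free ortho carbon through a chair transition state with the methyl group pseudo-equatorial; the ring carbon bonds to the allyl face that oxygen leaves, so the (S) ether centre is exchanged for the (R) benzylic centre and an (E)-propenyl group.

**Step 4**
Reactants: 8 5-[(1R,2E)-1-(furan-2-yl)but-2-en-1-yl]-2,2-dimethyl-1,3-benzodioxol-4-ol
Product: 9 5-[(1R,2E)-1-(furan-2-yl)but-2-en-1-yl]-2,2-dimethyl-1,3-benzodioxol-4-yl trifluoromethanesulfonate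
Conditions: PhNTf2, Et3N, DMAP (cat.), CH2Cl2, rt
Reagents that add atoms: N-phenylbis(trifluoromethanesulfonimide), O=S(=O)(N(c1ccccc1)S(=O)(=O)C(F)(F)F)C(F)(F)F
Why: O-sulfonylation of the phenol with a mild triflyl donor that spares furan and alkene; the stereocentre is not involved.

**Step 5**
Reactants: 9 5-[(1R,2E)-1-(furan-2-yl)but-2-en-1-yl]-2,2-dimethyl-1,3-benzodioxol-4-yl trifluoromethanesulfonate
Product: 10 5-[(1R)-1-(furan-2-yl)prop-2-en-1-yl]-2,2-dimethyl-1,3-benzodioxol-4-yl trifluoromethanesulfonate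
Conditions: Hoveyda–Grubbs II (5 mol %), ethylene (5 bar), 1,4-benzoquinone (10 mol %), toluene, 40 °C
Reagents that add atoms: ethylene, C=C
Why: Olefin cross-metathesis with ethylene (ethenolysis) trims propenyl to vinyl, driven by excess ethylene and loss of propene; benzoquinone suppresses Ru–H alkene migration, so the allylic centre stays intact.

**Step 6**
Reactants: 10 5-[(1R)-1-(furan-2-yl)prop-2-en-1-yl]-2,2-dimethyl-1,3-benzodioxol-4-yl trifluoromethanesulfonate
Product: 12 (4R)-4-(furan-2-yl)-7,8-(isopropylidenedioxy)-3,4-dihydronaphthalen-1(2H)-one, via B-alkyl-9-BBN adduct 11 (not isolated)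
Conditions: 9-BBN-H, THF, 0 °C → rt; then Pd(dppf)Cl2 (5 mol %), aq. K3PO4, KBr, CO (5 bar), 60 °C
Reagents that add atoms: carbon monoxide, [C-]#[O+]
Why: Anti-Markovnikov hydroboration followed by intramolecular carbonylative B-alkyl Suzuki–Miyaura coupling (oxidative addition to C–OTf, CO insertion, transmetalation, reductive elimination) closes the six-membered ketone exactly at the carbon that carried the Claisen oxygen.

**Step 7**
Reactants: 12 (4R)-4-(furan-2-yl)-7,8-(isopropylidenedioxy)-3,4-dihydronaphthalen-1(2H)-one; 13 3-methoxy-2-(trimethylsilyl)phenyl trifluoromethanesulfonate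
Product: 14 (4R)-7,8-(isopropylidenedioxy)-4-(8-methoxy-1,4-dihydro-1,4-epoxynaphthalen-1-yl)-3,4-dihydronaphthalen-1(2H)-one (both bridgehead diastereomers)
Conditions: 13 (1.5 equiv), CsF, MeCN, rt; regioisomer carried on and removed after step 8
Reagents that add atoms: none
Why: Fluoride-induced elimination gives 3-methoxybenzyne, which adds to the furan in a [4+2] cycloaddition (Diels–Alder); the unsubstituted furan C5 prefers the aryne carbon meta to OMe, which puts OMe next to the substituted bridgehead, but this preference is only modest.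

**Step 8**
Reactants: 14 (4R)-7,8-(isopropylidenedioxy)-4-(8-methoxy-1,4-dihydro-1,4-epoxynaphthalen-1-yl)-3,4-dihydronaphthalen-1(2H)-one
Product: 16 (4S)-7,8-dihydroxy-4-(4-hydroxy-8-methoxynaphthalen-1-yl)-3,4-dihydronaphthalen-1(2H)-one, via naphthol acetonide 15 (not isolated)
Conditions: TFA–H2O (9:1), CH2Cl2, 0 °C → rt
Reagents that add atoms: none
Why: Acid-catalysed opening of the oxygen bridge at the tertiary, o-methoxy-stabilised bridgehead, 1,2-hydride shift and enolisation give the 4-substituted 1-naphthol, and the same acid hydrolyses the catechol acetonide; the benzylic centre is untouched (the descriptor changes from R to S only because the CIP priorities change).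

**Compound list**
1 | 2,2-dimethyl-1,3-benzodioxol-4-ol | CC1(C)Oc2cccc(O)c2O1 | starting material
2 | (R)-but-3-yn-2-ol | C[C@@H](O)C#C | starting material
3 | (S)-4-(but-3-yn-2-yloxy)-2,2-dimethyl-1,3-benzodioxole | C[C@H](Oc1cccc2OC(C)(C)Oc12)C#C | intermediate
4 | 2-bromofuran | Brc1ccco1 | starting material
5 | (S,E)-2,2-dimethyl-4-{[4-(4,4,5,5-tetramethyl-1,3,2-dioxaborolan-2-yl)but-3-en-2-yl]oxy}-1,3-benzodioxole | C[C@H](Oc1cccc2OC(C)(C)Oc12)/C=C/B1OC(C)(C)C(C)(C)O1 | intermediate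
6 | (S,E)-4-{[4-(furan-2-yl)but-3-en-2-yl]oxy}-2,2-dimethyl-1,3-benzodioxole | C[C@H](Oc1cccc2OC(C)(C)Oc12)/C=C/c1ccco1 | intermediate
7 | 5-[(1R,2E)-1-(furan-2-yl)but-2-en-1-yl]-2,2-dimethyl-1,3-benzodioxol-4(5H)-one (ring C5 configuration not specified) | O=C1C(C=CC2=C1OC(C)(C)O2)[C@@H](/C=C/C)c1ccco1 | intermediate
8 | 5-[(1R,2E)-1-(furan-2-yl)but-2-en-1-yl]-2,2-dimethyl-1,3-benzodioxol-4-ol | C/C=C/[C@@H](c1ccco1)c1ccc2OC(C)(C)Oc2c1O | intermediate
9 | 5-[(1R,2E)-1-(furan-2-yl)but-2-en-1-yl]-2,2-dimethyl-1,3-benzodioxol-4-yl trifluoromethanesulfonate | C/C=C/[C@@H](c1ccco1)c1ccc2OC(C)(C)Oc2c1OS(=O)(=O)C(F)(F)F | intermediate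
10 | 5-[(1R)-1-(furan-2-yl)prop-2-en-1-yl]-2,2-dimethyl-1,3-benzodioxol-4-yl trifluoromethanesulfonate | C=C[C@@H](c1ccco1)c1ccc2OC(C)(C)Oc2c1OS(=O)(=O)C(F)(F)F | intermediate
11 | 5-[(1R)-3-(9-borabicyclo[3.3.1]nonan-9-yl)-1-(furan-2-yl)propyl]-2,2-dimethyl-1,3-benzodioxol-4-yl trifluoromethanesulfonate | B1(CC[C@@H](c2ccco2)c2ccc3OC(C)(C)Oc3c2OS(=O)(=O)C(F)(F)F)C2CCCC1CCC2 | intermediate
12 | (4R)-4-(furan-2-yl)-7,8-(isopropylidenedioxy)-3,4-dihydronaphthalen-1(2H)-one | O=C1CC[C@@H](c2ccco2)c2ccc3OC(C)(C)Oc3c12 | intermediate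
13 | 3-methoxy-2-(trimethylsilyl)phenyl trifluoromethanesulfonate | COc1cccc(OS(=O)(=O)C(F)(F)F)c1[Si](C)(C)C | starting material
14 | (4R)-7,8-(isopropylidenedioxy)-4-(8-methoxy-1,4-dihydro-1,4-epoxynaphthalen-1-yl)-3,4-dihydronaphthalen-1(2H)-one (bridgehead diastereomers) | O=C1CC[C@@H](C23OC(C=C2)c2cccc(OC)c23)c2ccc3OC(C)(C)Oc3c12 | intermediate
15 | (4S)-4-(4-hydroxy-8-methoxynaphthalen-1-yl)-7,8-(isopropylidenedioxy)-3,4-dihydronaphthalen-1(2H)-one | O=C1CC[C@@H](c2ccc(O)c3cccc(OC)c23)c2ccc3OC(C)(C)Oc3c12 | intermediate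
16 | (4S)-7,8-dihydroxy-4-(4-hydroxy-8-methoxynaphthalen-1-yl)-3,4-dihydronaphthalen-1(2H)-one | COc1cccc2c(O)ccc([C@@H]3CCC(=O)c4c3ccc(O)c4O)c12 | target

**Totals**
Total steps: 8. Longest linear sequence: 8 steps (1/2 → 16).

**Three steps most likely to fail, with fallbacks**

Step 3 (Claisen). The furyl-conjugated secondary allyl aryl ether can ionise, which would lead to a [1,3] shift, loss of phenol to a diene, or erosion of ee; a minor methyl-axial pathway also lowers ee. The fallback replaces the sigmatropic step by an anti-SN2′ arylcopper substitution; it sets out from 2, 4 and 1 and comes back at 8. Sonogashira coupling of 2 with 4 (Pd(PPh3)2Cl2, CuI, Et3N) gives (R)-4-(furan-2-yl)but-3-yn-2-ol F1, Red-Al reduces it to the (R,E)-allylic alcohol F2, and picolinic acid/EDC/DMAP gives the picolinate F3. Separately 1 is protected as its MOM ether F4 (MOMCl, iPr2NEt) and lithiated next to the OMOM group (n-BuLi, TMEDA) to the aryllithium F5. After transmetalation (MgBr2, CuBr·SMe2), F5 attacks F3 anti-SN2′ to give the MOM-protected diaryl methine F6, with the same configuration because retention at the carbinol plus anti attack equals inversion plus syn Claisen. Dilute HCl in MeOH removes the MOM group and returns 8.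

Step 6 (carbonylative ring closure). Direct B-alkyl Suzuki coupling to the five-membered indane can compete with CO insertion, and the triflate is doubly ortho-hindered. The fallback separates acyl transfer from ring closure; it sets out from 10 and comes back at 12. Pd-catalysed aminocarbonylation of 10 (Pd(OAc)2, Xantphos, CO, MeONHMe·HCl, K3PO4) gives the Weinreb amide F7. Hydroboration with 9-BBN gives the borane F8, and iodinolysis (I2, NaOMe) gives the primary iodide F9. t-BuLi at −78 °C forms the alkyllithium F10 by iodine–lithium exchange, and F10 closes onto the amide (Parham-type cycloacylation) to give 12.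

Step 7 (aryne cycloaddition), the most likely of the three to underperform. With a branched substituent on the furan the OMe-proximal and OMe-distal adducts may form in roughly equal amounts, so about half the material could be lost at a late stage. The fallback brings in the naphthalene pre-formed and regiodefined; it sets out from 5 and comes back at 15. Commercial 5-methoxy-1,4-naphthoquinone is reduced (Na2S2O4) to the diol F11. The unhindered hydroxyl is silylated (TIPSCl, imidazole) to F12, and the remaining hydroxyl, peri to OMe, is triflated (Tf2O, pyridine) to F13. Suzuki coupling of 5 with F13 in place of 4 gives the ether F14. The operations of steps 3–6 then give the Claisen phenol F15, its triflate F16, the vinyl compound F17, the borane F18 and the tetralone F19. TBAF removes the silyl group to give 15, which step 8 converts to 16.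

**Further compounds**
F1 | step 3 | (R)-4-(furan-2-yl)but-3-yn-2-ol | C[C@@H](O)C#Cc1ccco1
F2 | step 3 | (R,E)-4-(furan-2-yl)but-3-en-2-ol | C[C@@H](O)/C=C/c1ccco1
F3 | step 3 | (R,E)-4-(furan-2-yl)but-3-en-2-yl pyridine-2-carboxylate | C[C@@H](OC(=O)c1ccccn1)/C=C/c1ccco1
F4 | step 3 | 4-(methoxymethoxy)-2,2-dimethyl-1,3-benzodioxole | COCOc1cccc2OC(C)(C)Oc12
F5 | step 3 | [4-(methoxymethoxy)-2,2-dimethyl-1,3-benzodioxol-5-yl]lithium | [Li]c1ccc2OC(C)(C)Oc2c1OCOC
F6 | step 3 | 5-[(1R,2E)-1-(furan-2-yl)but-2-en-1-yl]-4-(methoxymethoxy)-2,2-dimethyl-1,3-benzodioxole | C/C=C/[C@@H](c1ccco1)c1ccc2OC(C)(C)Oc2c1OCOC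
F7 | step 6 | 5-[(1R)-1-(furan-2-yl)prop-2-en-1-yl]-N-methoxy-N,2,2-trimethyl-1,3-benzodioxole-4-carboxamide | C=C[C@@H](c1ccco1)c1ccc2OC(C)(C)Oc2c1C(=O)N(C)OC
F8 | step 6 | 5-[(1R)-3-(9-borabicyclo[3.3.1]nonan-9-yl)-1-(furan-2-yl)propyl]-N-methoxy-N,2,2-trimethyl-1,3-benzodioxole-4-carboxamide | B1(CC[C@@H](c2ccco2)c2ccc3OC(C)(C)Oc3c2C(=O)N(C)OC)C2CCCC1CCC2
F9 | step 6 | 5-[(1R)-1-(furan-2-yl)-3-iodopropyl]-N-methoxy-N,2,2-trimethyl-1,3-benzodioxole-4-carboxamide | ICC[C@@H](c1ccco1)c1ccc2OC(C)(C)Oc2c1C(=O)N(C)OC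
F10 | step 6 | {(3R)-3-(furan-2-yl)-3-[4-(methoxy(methyl)carbamoyl)-2,2-dimethyl-1,3-benzodioxol-5-yl]propyl}lithium | [Li]CC[C@@H](c1ccco1)c1ccc2OC(C)(C)Oc2c1C(=O)N(C)OC
F11 | step 7 | 5-methoxynaphthalene-1,4-diol | COc1cccc2c(O)ccc(O)c12
F12 | step 7 | 8-methoxy-4-(triisopropylsilyloxy)naphthalen-1-ol | COc1cccc2c(O[Si](C(C)C)(C(C)C)C(C)C)ccc(O)c12
F13 | step 7 | 8-methoxy-4-(triisopropylsilyloxy)naphthalen-1-yl trifluoromethanesulfonate | COc1cccc2c(O[Si](C(C)C)(C(C)C)C(C)C)ccc(OS(=O)(=O)C(F)(F)F)c12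
F14 | step 7 | (S,E)-4-({4-[8-methoxy-4-(triisopropylsilyloxy)naphthalen-1-yl]but-3-en-2-yl}oxy)-2,2-dimethyl-1,3-benzodioxole | C[C@H](Oc1cccc2OC(C)(C)Oc12)/C=C/c1ccc(O[Si](C(C)C)(C(C)C)C(C)C)c2cccc(OC)c12
F15 | step 7 | 5-{(1S,2E)-1-[8-methoxy-4-(triisopropylsilyloxy)naphthalen-1-yl]but-2-en-1-yl}-2,2-dimethyl-1,3-benzodioxol-4-ol | C/C=C/[C@@H](c1ccc(O[Si](C(C)C)(C(C)C)C(C)C)c2cccc(OC)c12)c1ccc2OC(C)(C)Oc2c1O
F16 | step 7 | 5-{(1S,2E)-1-[8-methoxy-4-(triisopropylsilyloxy)naphthalen-1-yl]but-2-en-1-yl}-2,2-dimethyl-1,3-benzodioxol-4-yl trifluoromethanesulfonate | C/C=C/[C@@H](c1ccc(O[Si](C(C)C)(C(C)C)C(C)C)c2cccc(OC)c12)c1ccc2OC(C)(C)Oc2c1OS(=O)(=O)C(F)(F)F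
F17 | step 7 | 5-{(1S)-1-[8-methoxy-4-(triisopropylsilyloxy)naphthalen-1-yl]prop-2-en-1-yl}-2,2-dimethyl-1,3-benzodioxol-4-yl trifluoromethanesulfonate | C=C[C@@H](c1ccc(O[Si](C(C)C)(C(C)C)C(C)C)c2cccc(OC)c12)c1ccc2OC(C)(C)Oc2c1OS(=O)(=O)C(F)(F)F
F18 | step 7 | 5-{(1S)-3-(9-borabicyclo[3.3.1]nonan-9-yl)-1-[8-methoxy-4-(triisopropylsilyloxy)naphthalen-1-yl]propyl}-2,2-dimethyl-1,3-benzodioxol-4-yl trifluoromethanesulfonate | B1(CC[C@@H](c2ccc(O[Si](C(C)C)(C(C)C)C(C)C)c3cccc(OC)c23)c2ccc3OC(C)(C)Oc3c2OS(=O)(=O)C(F)(F)F)C2CCCC1CCC2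
F19 | step 7 | (4S)-7,8-(isopropylidenedioxy)-4-[8-methoxy-4-(triisopropylsilyloxy)naphthalen-1-yl]-3,4-dihydronaphthalen-1(2H)-one | O=C1CC[C@@H](c2ccc(O[Si](C(C)C)(C(C)C)C(C)C)c3cccc(OC)c23)c2ccc3OC(C)(C)Oc3c12
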